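Everything rests on cutting ring B (the seven-membered ring C1, C5–C10) at C6–C7 and C9–C10. The feature exploited is the oxygenation pattern of ring B: the carbinol carbons C6 and C10 sit on either side of the C7–C8(CH3)–C9 segment, so this segment can enter as a 2-methyleneallyl bis-nucleophile between two formyl groups that stand trans on C5 and C1 of ring A. In one operation the key step forms both C–C bonds, closes ring B and creates the C6 and C10 carbinols; its 8-methylene group is a masked methyl. The precursor is a cyclopentane-1,2-dicarbaldehyde that already holds C1, C4 and C5, with the tertiary C4 hydroxyl left free to steer the first allylation by chelation.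

Key step: step 8

Remark on numbering: daucane numbering is used throughout. Ring A is the cyclopentane C1–C5 and ring B is C1, C5–C10. C1 bears the angular methyl, C4 the OH and isopropyl, C8 the methyl. β is the face of the angular methyl. The target is 1S,4R,5S,6S,10R (4β-OH, 6α-OCOAr, 10α-OAc, H5 α).

Assumption: the ligand antipode that gives (S)-11 in step 3 is assigned by analogy only; if the mirror-image series forms, the enantiomeric ligand is used, and every later stereocentre is substrate-controlled.

Step 1
Reactants: 1 (tributylstannyl)methanol; 2 benzyl bromide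
Product: 3 [(benzyloxy)methyl]tributylstannane
Conditions: NaH, Bu4NI (cat.), THF, 0 °C → rt
Reagents that add atoms: benzyl bromide 2, BrCc1ccccc1
Why: Williamson ether synthesis, in which the sodium alkoxide of the primary stannylmethanol is benzylated by SN2 and no stereocentre is involved.

Step 2
Reactants: 3 [(benzyloxy)methyl]tributylstannane; 4 3-methoxycyclopent-2-en-1-one
Product: 7 3-[(benzyloxy)methyl]cyclopent-2-en-1-one, via benzyloxymethyllithium 5 (not isolated), via lithium alkoxide adduct 6 (not isolated)
Conditions: n-BuLi, THF, −78 °C; then 4, −78 → 0 °C; then 1 M HCl, rt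
Reagents that add atoms: [(benzyloxy)methyl]tributylstannane 3, CCCC[Sn](CCCC)(CCCC)COCc1ccccc1; water, O
Why: Tin–lithium exchange gives the α-alkoxy organolithium 5, which adds 1,2 to the vinylogous ester, and acid hydrolysis of adduct 6 with loss of methanol and water transposes the carbonyl (Stork–Danheiser sequence) to the 3-substituted enone that carries C10.

Step 3
Reactants: 7 3-[(benzyloxy)methyl]cyclopent-2-en-1-one; 8 trimethylaluminium; 9 trimethylsilyl trifluoromethanesulfonate
Product: 11 {[(3S)-3-[(benzyloxy)methyl]-3-methylcyclopent-1-en-1-yl]oxy}trimethylsilane, via dimethylaluminium enolate 10 (not isolated)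
Conditions: Cu(OTf)2 (5 mol %), BINOL-derived phosphoramidite ligand (10 mol %), 8 (2 equiv), Et2O, −30 °C; then 9, −30 → 0 °C
Reagents that add atoms: trimethylaluminium 8, C[Al](C)C; trimethylsilyl trifluoromethanesulfonate 9, C[Si](C)(C)OS(=O)(=O)C(F)(F)F
Why: Copper-catalysed enantioselective conjugate addition of a trialkylaluminium to a β-substituted cyclopentenone, in which the chiral copper–phosphoramidite complex selects the enone face and sets the quaternary C1 as S, while O-silylation of the regiodefined enolate 10 stores the C4=C5 enolate position for the next step.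

Step 4
Reactants: 11 silyl enol ether; 12 benzyl chloromethyl ether
Product: 13 (2S,3S)-2,3-bis[(benzyloxy)methyl]-3-methylcyclopentan-1-one (C6 arm trans to C10 arm)
Conditions: TiCl4, CH2Cl2, −78 °C
Reagents that add atoms: benzyl chloromethyl ether 12, ClCOCc1ccccc1
Why: Lewis-acid-mediated α-alkylation of a silyl enol ether with an SN1-active chloromethyl ether (Mukaiyama-type alkylation), in which the benzyloxymethyl cation attacks C5 on the face opposite the larger, TiCl4-coordinated C10 arm so that C6 ends trans to C10 (5S), and because C5 stays epimerisable the same trans isomer can also be enriched by base equilibration.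

Step 5
Reactants: 13 ketone; 14 isopropylmagnesium chloride
Product: 15 (1R,2S,3S)-2,3-bis[(benzyloxy)methyl]-3-methyl-1-(propan-2-yl)cyclopentan-1-ol
Conditions: CeCl3 (anhydrous), THF, −78 → 0 °C; then aq NH4Cl
Reagents that add atoms: isopropylmagnesium chloride 14, CC(C)[Mg]Cl
Why: Cerium-assisted Grignard 1,2-addition, which suppresses enolisation and β-hydride reduction of the hindered cyclopentanone, with the nucleophile approaching C4 anti to the vicinal C6 arm (α face) so that isopropyl ends cis to H5 and the new hydroxyl cis to C6 (4R).

Step 6
Reactants: 15 dibenzyl ether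
Product: 16 (1R,2S,3S)-2,3-bis(hydroxymethyl)-3-methyl-1-(propan-2-yl)cyclopentan-1-ol
Conditions: H2 (1 atm), Pd/C, EtOH, rt
Reagents that add atoms: none
Why: Catalytic hydrogenolysis cleaves both benzyl ethers at once, touches no stereocentre and leaves the tertiary alcohol intact; this triol is the point at which enantiomeric purity should be raised by recrystallisation.

Step 7
Reactants: 16 triol
Product: 17 (1S,2R,3R)-3-hydroxy-1-methyl-3-(propan-2-yl)cyclopentane-1,2-dicarbaldehyde (formyl groups trans; C4 hydroxyl free)
Conditions: (COCl)2, DMSO, CH2Cl2, −78 °C; then Et3N, −78 → 0 °C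
Reagents that add atoms: none
Why: Swern oxidation activates both primary hydroxyls before base is added, so the dialdehyde should form without lactol or lactone detours, the tertiary alcohol cannot be oxidised, and the now enolisable C5 already has the thermodynamically preferred configuration (formyl trans to isopropyl and to the C10 formyl group).

Step 8
Reactants: 17 hydroxy dialdehyde; 18 3-chloro-2-(chloromethyl)prop-1-ene
Product: 20 8-methylenedaucane-4β,6α,10α-triol (1S,4R,5S,6S,10R), via chloromethallyl carbinol aldehyde 19 (not isolated)
Conditions: In powder (3 equiv), NaI (20 mol %), THF/H2O 1:3, 0.02 M, slow addition of 18 (1.1 equiv), rt → 45 °C, ultrasound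
Reagents that add atoms: 3-chloro-2-(chloromethyl)prop-1-ene 18, C=C(CCl)CCl
Why: Indium inserts into one allylic C–Cl bond of 18 (iodide exchange speeds this up) and the allylindium adds through a six-membered, metal-bridged chair to the C6 formyl group to give 19; insertion into the second C–Cl bond and intramolecular allylation of the C10 formyl group then complete the (4+3) annulation. Both events are known reaction types, namely the aqueous Barbier allylation with 2-(halomethyl)allyl halides, including their double addition as trimethylenemethane dianion equivalents, and the indium-mediated intramolecular allylation that closes medium carbocycles; here they are applied in sequence to a new substrate. Ring B closes in a 7-exo-trig mode, C9 attacking C10 with the carbonyl oxygen outside the forming ring, and a lactol between O6 and C10 should not intervene because it would be a strained trans-fused bicyclo[3.3.0] system. C6 is controlled by chelation: trivalent indium bridges the free C4 hydroxyl and the C6 carbonyl oxygen, which stand cis on ring A, so the carbonyl lies over C4 and the allyl group enters from the side of H5, away from C1, giving the 6α (6S) carbinol, whereas a bulky silyl ether on O4 would make C4 the largest Felkin–Anh substituent and favour the opposite face. C10 is controlled by the tether: a metal-bridged closure is possible only with C1 axial in the chair, which puts O10 axial in ring B and anti to the angular methyl (10α, 10R), and since this centre is erased in step 10 its control is not critical. The selectivity needed is a first attack at C6 and a second attack that is intramolecular; the first is secured by chelation activation of the C6 formyl group and the neopentyl shielding of C10, the second by about one equivalent of 18 added slowly at high dilution.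

Step 9
Reactants: 20 triol; 21 4-methoxybenzoyl chloride
Product: 22 6α-(4-methoxybenzoyloxy)-8-methylenedaucane-4β,10α-diol
Conditions: 21 (1.1 equiv), pyridine, DMAP (cat.), CH2Cl2, 0 °C
Reagents that add atoms: 4-methoxybenzoyl chloride 21, COc1ccc(cc1)C(Cl)=O
Why: DMAP-catalysed acylation under kinetic control, in which the equatorial C6 hydroxyl, a hydrogen-bond donor to the C4 hydroxyl, should react ahead of the axial, neopentyl C10 hydroxyl and the tertiary C4 hydroxyl, with retention at C6.

Step 10
Reactants: 22 hydroxy ester
Product: 23 4β-hydroxy-6α-(4-methoxybenzoyloxy)-8-methylenedaucan-10-one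
Conditions: Dess–Martin periodinane, pyridine, CH2Cl2, 0 °C → rt
Reagents that add atoms: none
Why: Dess–Martin oxidation converts the only remaining secondary alcohol into the C10 ketone under near-neutral conditions that leave the ester, the tertiary alcohol and the 8-methylene group in place.

Step 11
Reactants: 23 β,γ-unsaturated ketone
Product: 24 4β-hydroxy-6α-(4-methoxybenzoyloxy)dauc-8-en-10-one
Conditions: DBU (20 mol %), CH2Cl2, 0 °C
Reagents that add atoms: none
Why: Base-catalysed conjugation of a β,γ-unsaturated ketone, in which DBU removes the doubly activated C9 proton and the dienolate is reprotonated at the exocyclic carbon, turning the 8-methylene group into the C8 methyl and fixing the olefin as C8=C9, while catalytic base and low temperature keep the slower γ-deprotonation at C7, and with it loss of the C6 ester, out of play.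

Step 12
Reactants: 24 enone
Product: 25 6α-(4-methoxybenzoyloxy)dauc-8-ene-4β,10β-diol (10S)
Conditions: NaBH4, CeCl3·7H2O, MeOH, −20 → 0 °C
Reagents that add atoms: none
Why: Luche reduction gives clean 1,2-reduction, and hydride should add to C10 from the α face, anti to the axial C1 methyl that stands nearly perpendicular to the carbonyl plane, giving the pseudo-equatorial 10β-alcohol, which is the epimer of what the target needs.

Step 13
Reactants: 25 allylic alcohol; 26 acetic acid
Product: 27 10α-acetoxy-6α-(4-methoxybenzoyloxy)dauc-8-en-4β-ol (1S,4R,5S,6S,10R), the target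
Conditions: PPh3, DIAD, 26, toluene, 0 °C → rt
Reagents that add atoms: acetic acid 26, CC(=O)O
Why: Mitsunobu esterification, in which acetate displaces the activated allylic oxygen by SN2 from the same open α face that hydride used, inverting C10 to the required pseudo-axial 10α-acetate (10R), a substitution known for secondary carbinols next to a methyl-bearing quaternary carbon, while the tertiary C4 hydroxyl is not activated.

Compound list
1 | (tributylstannyl)methanol | CCCC[Sn](CCCC)(CCCC)CO | starting material
2 | benzyl bromide | BrCc1ccccc1 | starting material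
3 | [(benzyloxy)methyl]tributylstannane | CCCC[Sn](CCCC)(CCCC)COCc1ccccc1 | intermediate
4 | 3-methoxycyclopent-2-en-1-one | COC1=CC(=O)CC1 | starting material
5 | benzyloxymethyllithium | [Li]COCc1ccccc1 | intermediate
6 | lithium 1-[(benzyloxy)methyl]-3-methoxycyclopent-2-en-1-olate (racemic) | [Li]OC1(COCc2ccccc2)CCC(OC)=C1 | intermediate
7 | 3-[(benzyloxy)methyl]cyclopent-2-en-1-one | O=C1CCC(COCc2ccccc2)=C1 | intermediate
8 | trimethylaluminium | C[Al](C)C | starting material
9 | trimethylsilyl trifluoromethanesulfonate | C[Si](C)(C)OS(=O)(=O)C(F)(F)F | starting material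
10 | dimethylaluminium (3S)-3-[(benzyloxy)methyl]-3-methylcyclopent-1-en-1-olate | c1ccccc1COC[C@@]2(C)CCC(O[Al](C)C)=C2 | intermediate
11 | {[(3S)-3-[(benzyloxy)methyl]-3-methylcyclopent-1-en-1-yl]oxy}trimethylsilane | c1ccccc1COC[C@@]2(C)CCC(O[Si](C)(C)C)=C2 | intermediate
12 | benzyl chloromethyl ether | ClCOCc1ccccc1 | starting material
13 | (2S,3S)-2,3-bis[(benzyloxy)methyl]-3-methylcyclopentan-1-one | c1ccccc1COC[C@@]2(C)CCC(=O)[C@@H]2COCc3ccccc3 | intermediate
14 | isopropylmagnesium chloride | CC(C)[Mg]Cl | starting material
15 | (1R,2S,3S)-2,3-bis[(benzyloxy)methyl]-3-methyl-1-(propan-2-yl)cyclopentan-1-ol | c1ccccc1COC[C@@]2(C)CC[C@@](O)(C(C)C)[C@@H]2COCc3ccccc3 | intermediate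
16 | (1R,2S,3S)-2,3-bis(hydroxymethyl)-3-methyl-1-(propan-2-yl)cyclopentan-1-ol | OC[C@@]1(C)CC[C@@](O)(C(C)C)[C@@H]1CO | intermediate
17 | (1S,2R,3R)-3-hydroxy-1-methyl-3-(propan-2-yl)cyclopentane-1,2-dicarbaldehyde | O=C[C@@]1(C)CC[C@@](O)(C(C)C)[C@@H]1C=O | intermediate
18 | 3-chloro-2-(chloromethyl)prop-1-ene | C=C(CCl)CCl | starting material
19 | (1S,2S,3R)-2-[(1S)-3-(chloromethyl)-1-hydroxybut-3-en-1-yl]-3-hydroxy-1-methyl-3-(propan-2-yl)cyclopentane-1-carbaldehyde | O=C[C@@]1(C)CC[C@@](O)(C(C)C)[C@@H]1[C@@H](O)CC(=C)CCl | intermediate
20 | 8-methylenedaucane-4β,6α,10α-triol | O[C@H]1CC(=C)C[C@@H](O)[C@@]2(C)CC[C@@](O)(C(C)C)[C@H]12 | intermediate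
21 | 4-methoxybenzoyl chloride | COc1ccc(cc1)C(Cl)=O | starting material
22 | 6α-(4-methoxybenzoyloxy)-8-methylenedaucane-4β,10α-diol | COc1ccc(cc1)C(=O)O[C@H]2CC(=C)C[C@@H](O)[C@@]3(C)CC[C@@](O)(C(C)C)[C@H]23 | intermediate
23 | 4β-hydroxy-6α-(4-methoxybenzoyloxy)-8-methylenedaucan-10-one | COc1ccc(cc1)C(=O)O[C@H]2CC(=C)CC(=O)[C@@]3(C)CC[C@@](O)(C(C)C)[C@H]23 | intermediate
24 | 4β-hydroxy-6α-(4-methoxybenzoyloxy)dauc-8-en-10-one | COc1ccc(cc1)C(=O)O[C@H]2CC(C)=CC(=O)[C@@]3(C)CC[C@@](O)(C(C)C)[C@H]23 | intermediate
25 | 6α-(4-methoxybenzoyloxy)dauc-8-ene-4β,10β-diol | COc1ccc(cc1)C(=O)O[C@H]2CC(C)=C[C@H](O)[C@@]3(C)CC[C@@](O)(C(C)C)[C@H]23 | intermediate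
26 | acetic acid | CC(=O)O | starting material
27 | 10α-acetoxy-6α-(4-methoxybenzoyloxy)dauc-8-en-4β-ol (CNP0256979.2) | COc1ccc(C(=O)O[C@H]2CC(C)=C[C@@H](OC(C)=O)[C@@]3(C)CC[C@@](O)(C(C)C)[C@H]23)cc1 | target

Total step count: 13. Longest linear sequence: 13 (1 → 27).

Steps most likely to fail

Step 8. After the first allylation, the second allylindium may be protonated by water, or may react with another dialdehyde molecule, faster than it closes onto the shielded C10 formyl group. Ring B would then not form. The fallback closes ring B by olefin metathesis instead of a second allylation; it sets out from 17 and comes back at 24. Compound 17 is methallylated at C6 with 3-chloro-2-methylprop-1-ene, In and NaI in THF/H2O under the same chelation control to give the methallyl carbinol aldehyde F1. Excess vinylmagnesium bromide adds to the C10 formyl group to give the triol diene F2, of which both C10 epimers are usable. Ring-closing metathesis with the second-generation Grubbs catalyst, RuCl2(=CHPh)(PCy3)(SIMes), in refluxing CH2Cl2 closes ring B directly with the C8=C9 olefin to give dauc-8-ene-4β,6α,10-triol F3. MnO2 oxidises only the allylic C10 hydroxyl to give 4β,6α-dihydroxydauc-8-en-10-one F4. Acylation of its single secondary hydroxyl with 21 (pyridine, DMAP) gives 24.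

Step 13. Activation of the allylic hydroxyl next to the quaternary C1 may be sluggish, and ionisation with allylic transposition or 1,4-elimination may compete with clean inversion. The fallback keeps the C10–O bond made in step 8 rather than rebuilding it; it sets out from 22 and comes back at 27. The axial 10α-hydroxyl of 22 is acetylated with retention (Ac2O, DMAP, Et3N, CH2Cl2) to give 10α-acetoxy-6α-(4-methoxybenzoyloxy)-8-methylenedaucan-4β-ol F5. The exocyclic olefin is then moved into the ring with RhCl3·3H2O (cat.) in hot ethanol. This migration is not directed toward C9, so 27 would have to be separated from the 7-ene regioisomer F6. That separation is the price for avoiding substitution at C10.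

Step 9. Discrimination between the two hindered secondary hydroxyls may be insufficient, leading to acylation at the wrong oxygen or at both. The fallback differentiates by hydroxyl-directed reduction rather than by acylation rate; it sets out from 20 and comes back at 23. Both secondary alcohols of 20 are oxidised (Dess–Martin periodinane, pyridine) to 4β-hydroxy-8-methylenedaucane-6,10-dione F7. Me4NBH(OAc)3 in MeCN/AcOH at −20 °C binds to the C4 hydroxyl and reduces only the β-hydroxy ketone at C6 (Evans–Saksena reduction). It delivers hydride to the β face through a chair-like six-membered transition state and gives 4β,6α-dihydroxy-8-methylenedaucan-10-one F8. Acylation of its single secondary hydroxyl with 21 gives 23. The same detour would repair C6 if chelation control in step 8 fell short.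

Further compounds
F1 | step 8 | (1S,2S,3R)-3-hydroxy-2-[(1S)-1-hydroxy-3-methylbut-3-en-1-yl]-1-methyl-3-(propan-2-yl)cyclopentane-1-carbaldehyde | O=C[C@@]1(C)CC[C@@](O)(C(C)C)[C@@H]1[C@@H](O)CC(C)=C
F2 | step 8 | triol diene from vinyl addition to C10 of F1 (both C10 epimers) | C=CC(O)[C@@]1(C)CC[C@@](O)(C(C)C)[C@@H]1[C@@H](O)CC(C)=C
F3 | step 8 | dauc-8-ene-4β,6α,10-triol (both C10 epimers) | O[C@H]1CC(C)=CC(O)[C@@]2(C)CC[C@@](O)(C(C)C)[C@H]12
F4 | step 8 | 4β,6α-dihydroxydauc-8-en-10-one | O[C@H]1CC(C)=CC(=O)[C@@]2(C)CC[C@@](O)(C(C)C)[C@H]12
F5 | step 13 | 10α-acetoxy-6α-(4-methoxybenzoyloxy)-8-methylenedaucan-4β-ol | COc1ccc(cc1)C(=O)O[C@H]2CC(=C)C[C@@H](OC(C)=O)[C@@]3(C)CC[C@@](O)(C(C)C)[C@H]23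
F6 | step 13 | 10α-acetoxy-6α-(4-methoxybenzoyloxy)dauc-7-en-4β-ol | COc1ccc(cc1)C(=O)O[C@H]2C=C(C)C[C@@H](OC(C)=O)[C@@]3(C)CC[C@@](O)(C(C)C)[C@H]23
F7 | step 9 | 4β-hydroxy-8-methylenedaucane-6,10-dione | O=C1CC(=C)CC(=O)[C@@]2(C)CC[C@@](O)(C(C)C)[C@H]12
F8 | step 9 | 4β,6α-dihydroxy-8-methylenedaucan-10-one | O[C@H]1CC(=C)CC(=O)[C@@]2(C)CC[C@@](O)(C(C)C)[C@H]12
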